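## Structural features

The target is a 2,3-dihydro-1-benzofuran: benzene ring A (C3a, C4 to C7, C7a) is fused to a dihydrofuran ring (O1, C2, C3). C2 carries a 3,4-dihydroxyphenyl group, C3 a carboxyl group esterified with the 5-hydroxyl of (−)-shikimic acid, C4 an (E)-2-carboxyethenyl chain and C7 a phenol; C5 and C6 carry hydrogen. The two stereocentres C2 (S) and C3 (R) are adjacent and cis, the less stable arrangement. The three contiguous shikimate stereocentres are joined to them only through the ester oxygen and cannot control them. C3–H is benzylic and alpha to an ester, so base epimerises it to trans or opens the ring by loss of the O1 phenoxide; the C2–O1 bond is a benzylic ether of an oxygenated aryl group and can ionise in acid. The catechol, the two conjugated alkenes and the single ester link exclude late hydrogenation, hydroxide and strong oxidants, and the C3 carbonyl is peri to the C4 carbon, so a free hydroxymethyl at C4 can lactonise onto a C3 ester. The real difficulty is the cis stereodiad combined with a ring A that carries four different contiguous substituents. The key step uses the pattern of ring A (oxygen at C7, carbon at C4, hydrogen at C5 and C6): C7 with its oxygen comes from a carboxyl group, C6 and C5 from a two-carbon chain, C4 from a substituted alkene carbon, and C3a and C7a from the beta and the free alpha carbon of a furan whose other two carbons already hold the C3 carboxyl and the C2 aryl group.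

## Logic of the disconnections

**29 to 28.** The O–C bonds of two tert-butyl esters, two isopropylidene acetals and one methoxymethyl ether are cut. All five fall to one acid, so the acids, the catechol, the diol and the phenol appear together in a last step without base or hydrogen. The gain is that every earlier intermediate is neutral and easy to handle. The demand is that the acid spares the ester between the two halves and does not ionise the C2–O1 bond.

**28 to 26 and 27.** The C=C bond of the C4 acrylate is cut. This alkene cannot be present when C2=C3 is hydrogenated, and the stabilised ylide 27 installs it without added base. The gain is the loss of a three-carbon chain, leaving an aryl aldehyde. The demand is E selectivity and no epimerisation at C3.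

**26 to 24 (through 25).** No skeletal bond is cut; the aldehyde carbon is taken back to a silyl-protected hydroxymethyl group. A silyl ether at this carbon is inert to every step from 9 onward. The demand is that 25, whose hydroxyl is peri to the C3 ester, is oxidised before it lactonises.

**24 to 20 and 23.** The ester C–O bond between the C3 carbonyl and O5 of the cyclohexene is cut. This is the most convergent cut and separates the chiral-pool half from the aromatic half. The demand is acyl activation (retention at C5) without loss of the cis configuration at C3.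

**23 to 22 to 21.** Acetal C–O bonds and the tert-butyl ester O–C bond are cut. Three stereocentres are bought with 21. The demand is that the acetal selects the cis 3,4-diol and leaves O5 free.

**20 to 19.** The C2–H and C3–H bonds are cut. This removes both new stereocentres at once and leads to a flat benzofuran; syn addition of hydrogen gives cis by necessity. The demand is face-selective hydrogenation of a tetrasubstituted heteroaromatic C=C bond, directed by the free carboxyl group.

**19 to 18 to 16 (through 17).** The C3 ester O–ethyl bond is restored and the C7 methoxymethyl ether is taken back to the acetate that the ring synthesis delivers. The acetate is exchanged for a group that survives hydroxide and falls to the final acid. The exchange runs through 17, so the aryloxide is alkylated as it forms and the free phenol is never handled. The demand is that this happens cold and before hot hydroxide is used, since at that temperature a para-aryloxide could expel the benzylic oxygen as a quinone methide.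

**16 to 11 (key).** The C7–C7a bond (and the acetyl–O7 bond) is cut. One cut turns a benzene ring with four different substituents into a trisubstituted furan bearing a four-carbon acid chain, with the regiochemistry fixed by the single free furan alpha carbon. The demand is a chain that is cis to the furan or can become so, and substituents inert to hot anhydride.

**11 to 9 and 10.** The chain C3=C4 double bond is cut (Wittig). The oxygen on the alkene substituent is carried as a triisopropylsilyl ether and not as an ester, for three reasons:
- an ester would be attacked or enolised by the basic ylide;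
- it would be a leaving group vinylogous to the enolate in the ring synthesis;
- after the later ester hydrolysis it would leave a free hydroxymethyl beside the C3 carboxyl.

The demand is olefination of a hindered ketone by a carboxylate-bearing ylide; the alkene geometry is not critical.

**9 to 8 to 5.** The O–Si bond and then the C–C bond between the ketone carbonyl and the oxygenated methylene are cut. The ketone is an acid chloride plus a hydroxymethyl anion equivalent, and a ketene silyl acetal serves without diazomethane. The demand is a free C4 carboxyl beside an intact C3 ester.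

**5 to 4.** One ester O–ethyl bond is cut. The demand is hydrolysis of the C4 ester only, which its lower steric and electronic shielding should allow.

**4 to 2 and 3; 2 to 1.** The furan C2–aryl bond is cut (C–H arylation; the two alpha positions of 3 are equivalent), then the acetal bonds of 2. The demand is mono-arylation.

## Other disconnections considered

**Alternative 1:** The cut is the C2–C3 bond. The precursor is the aryldiazoacetate A1, the shikimate ester of a ring A arylacetic acid that already carries the acrylate, a C7 silyl ether and an ortho (3,4-isopropylidenedioxy)benzyloxy group. A chiral dirhodium tetracarboxylate such as Rh2(PTTL)4, in the enantiomer that leads to the (2S,3R) series, would form a divalent rhodium carbenoid at C3, which inserts into the benzylic C–H bond of the ortho benzyloxy group and closes the dihydrofuran ring to give the fully protected target A2.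
- In its favour: the ring and both stereocentres are made in one step, and insertions of this type characteristically give the cis 2-aryl-3-carboxylate. On stereocontrol this alternative is the better plan, since the chosen route must force a syn hydrogenation of a benzofuran. The shikimate ester is made on an achiral arylacetic acid, so no epimerisable acid is coupled, which is also better. A2 is one deprotection from the target.
- Against it here: the carbenoid carbon lies between two ortho substituents, which hinders diazo transfer and carbenoid formation. The carbenoid could be intercepted by the shikimate alkene, by the C–H bond next to the acetonide oxygen of the ester alkyl group, or by the ortho acrylate. The chiral catalyst and the chiral ester may be a mismatched pair. Ring A with four contiguous substituents must be made by classical aromatic chemistry.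
- Comparison: the mechanism is better precedented than step 10, the step count is probably equal or lower, and the final acid deprotection is the same (equal). The chosen plan is better only in how it obtains ring A.

**Alternative 2:** The cuts are C3a–C7a and C6–C7, opening ring A and the dihydrofuran ring together to the furan ynol ether A3. A cationic monovalent gold complex such as (Ph3P)AuNTf2 would activate the ethynyl ether; furan C2 attacks the oxygen-bearing alkyne carbon, the furan opens and recloses with transfer of its oxygen, and the cis phenol A4 results.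
- In its favour: like the chosen plan it uses a furan as a latent benzene ring, but it closes both rings at once and gives the free C7 phenol directly, which is better in ring economy. C2 and C3 are set beforehand in an open chain and are not touched, so no benzofuran hydrogenation is needed, which is better on that point.
- Against it here: the ynol ether of a secondary, electron-rich benzylic alcohol is hard to make and prone to ionisation and hydration. C3 and C4 emerge as two silyl-protected hydroxymethyl groups that must be differentiated and oxidised, C3 through an aldehyde alpha to the cis stereocentre. The esterification with 23 then carries the same epimerisation risk as step 13 (equal).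
- Comparison: the chosen plan forms only one bond in its key step but has the C3 carboxyl at the right oxidation level from the start and needs far fewer steps after ring formation.

**Alternative 3:** The cuts are O1–C2, the C3–carbonyl bond and the ester C–O bond, giving three components: the (E)-2-hydroxystilbene A5, carbon monoxide and alcohol 23. Divalent palladium (for example Pd(OCOCF3)2 with a chiral ligand and benzoquinone as reoxidant) would add the phenoxide and the metal syn across the alkene, insert CO into the C3–palladium bond with retention, and the acyl palladium would be cleaved by 23 to give A6, which is the same compound as 26.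
- In its favour: it is the most convergent plan; A6 is two steps from the target and the ester is formed under neutral conditions without activating a cis acid. In step economy and in avoiding step 13 it is better than the chosen plan.
- Against it here: the 5-endo oxypalladation of a hydroxystilbene is reversible and its usual outcome under divalent palladium is the 2-arylbenzofuran. Syn or anti addition depends on anion and ligand, so cis is not secured. The absolute configuration would rest on a ligand effect without close precedent for stilbenes. A hindered secondary alcohol in near-stoichiometric amount must capture the acyl palladium, where such reactions normally use the alcohol as solvent.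
- Comparison: the chosen plan is longer, but apart from step 10 each bond formation has close precedent; this alternative puts regio-, diastereo-, enantio- and three-component selectivity into one step.

Key step: step 7

Assumption: the Wittig product 11 is drawn as its 3E isomer; the 3Z isomer formed with it is carried along, because the two are expected to interconvert under the conditions of step 7.

Assumption: the sense of induction in step 10 cannot be assigned from precedent; the ligand enantiomer is taken to be the one that delivers hydrogen to the face giving (2S,3R).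

## Route

Step 1
Reactants: 1 4-bromocatechol
Product: 2 5-bromo-2,2-dimethyl-1,3-benzodioxole
Conditions: 2,2-dimethoxypropane, TsOH·H2O (cat.), toluene, reflux (4 Å sieves in a Soxhlet)
Reagents that add atoms: 2,2-dimethoxypropane, COC(C)(C)OC
Why: Acid-catalysed transacetalisation of the catechol, driven by removal of methanol; the five-membered benzodioxole is the only ketal a catechol can form.

Step 2
Reactants: 2 5-bromo-2,2-dimethyl-1,3-benzodioxole; 3 diethyl furan-3,4-dicarboxylate (3 equiv)
Product: 4 diethyl 2-(2,2-dimethyl-1,3-benzodioxol-5-yl)furan-3,4-dicarboxylate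
Conditions: Pd(OAc)2 (5 mol%), PCy3·HBF4 (10 mol%), PivOH (30 mol%), K2CO3, DMAc, 110 °C
Reagents that add atoms: none
Why: Palladium-catalysed direct C–H arylation by concerted metalation–deprotonation at the aryl palladium pivalate; the two furan alpha C–H bonds of 3 are equivalent and acidified by the flanking esters, and the excess of 3 should suppress a second arylation.

Step 3
Reactants: 4 diethyl 2-(2,2-dimethyl-1,3-benzodioxol-5-yl)furan-3,4-dicarboxylate
Product: 5 5-(2,2-dimethyl-1,3-benzodioxol-5-yl)-4-(ethoxycarbonyl)furan-3-carboxylic acid
Conditions: KOH (1.0 equiv), EtOH/H2O, 0 °C to rt; then 1 M HCl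
Reagents that add atoms: potassium hydroxide, [K+].[OH-]
Why: Regioselective saponification: the ester next to C5–H is open to hydroxide, whereas the ester next to the aryl group is shielded by the twisted ring and is the less electrophilic vinylogous carbonate of an aryl-substituted enol ether; one equivalent of base and the charge of the first carboxylate should stop the reaction at the mono-acid.

Step 4
Reactants: 5 5-(2,2-dimethyl-1,3-benzodioxol-5-yl)-4-(ethoxycarbonyl)furan-3-carboxylic acid
Product: 8 ethyl 2-(2,2-dimethyl-1,3-benzodioxol-5-yl)-4-(hydroxyacetyl)furan-3-carboxylate, via acid chloride 6 (not isolated), via silylated keto ester 7 (not isolated)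
Conditions: (COCl)2, DMF (cat.), CH2Cl2, 0 °C to rt; then tris(trimethylsilyloxy)ethylene, SnCl4 (2 mol%), CH2Cl2, rt; then 0.5 M HCl, dioxane, 60 °C
Reagents that add atoms: tris(trimethylsilyloxy)ethylene, C[Si](C)(C)OC=C(O[Si](C)(C)C)O[Si](C)(C)C
Why: C-acylation of the ketene tris(silyl) acetal by the acid chloride, then hydrolysis and decarboxylation of the alpha-hydroxy beta-keto acid, a known one-carbon homologation of acid chlorides to hydroxymethyl ketones that needs no diazomethane. The ethyl ester and the acetonide should be inert; 8 is silylated without delay because its hydroxyl faces the neighbouring ester.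

Step 5
Reactants: 8 ethyl 2-(2,2-dimethyl-1,3-benzodioxol-5-yl)-4-(hydroxyacetyl)furan-3-carboxylate
Product: 9 ethyl 2-(2,2-dimethyl-1,3-benzodioxol-5-yl)-4-[(triisopropylsilyloxy)acetyl]furan-3-carboxylate
Conditions: iPr3SiCl, imidazole, DMF, rt
Reagents that add atoms: triisopropylsilyl chloride, CC(C)[Si](Cl)(C(C)C)C(C)C
Why: Standard silylation of a primary alcohol; the bulky silyl ether has no carbonyl for the ylide of step 6 to attack, is a poor leaving group in step 7 and survives the hydroxide of step 9, so this carbon is never a free alcohol beside the C3 carboxyl.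

Step 6
Reactants: 9 ethyl 2-(2,2-dimethyl-1,3-benzodioxol-5-yl)-4-[(triisopropylsilyloxy)acetyl]furan-3-carboxylate; 10 (2-carboxyethyl)triphenylphosphonium bromide
Product: 11 (3E)-4-[5-(2,2-dimethyl-1,3-benzodioxol-5-yl)-4-(ethoxycarbonyl)furan-3-yl]-5-(triisopropylsilyloxy)pent-3-enoic acid
Conditions: 10 (1.5 equiv), NaHMDS (3.0 equiv), THF, −78 to 0 °C; then 9, 0 °C to rt; then 1 M HCl to pH 3
Reagents that add atoms: none
Why: Wittig olefination with the carboxylate-bearing ylide gives the beta,gamma-unsaturated acid directly; the ketone is activated by its alpha oxygen and the furan ester, and a mixture of alkene isomers is acceptable because they converge in step 7.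

Step 7
Reactants: 11 (3E)-4-[5-(2,2-dimethyl-1,3-benzodioxol-5-yl)-4-(ethoxycarbonyl)furan-3-yl]-5-(triisopropylsilyloxy)pent-3-enoic acid
Product: 16 ethyl 7-acetoxy-2-(2,2-dimethyl-1,3-benzodioxol-5-yl)-4-[(triisopropylsilyloxy)methyl]-1-benzofuran-3-carboxylate, via mixed anhydride 12 (not isolated), via dienylketene 13 (not isolated), via cyclohexadienone 14 (not isolated), via benzofuran-7-ol 15 (not isolated)
Conditions: Ac2O, NaOAc (anhydrous), 125 °C
Reagents that add atoms: acetic anhydride, CC(=O)OC(C)=O
Why: Acetic anhydride converts 11 into the mixed anhydride 12, and acetate removes its acidic alpha hydrogen with loss of acetate to give the dienylketene 13, in which the ketene C=C, the chain C=C and the furan C4=C5 bond form a hexatriene. Thermal disrotatory six-electron electrocyclisation joins the ketene carbon to the furan alpha carbon (C7–C7a) and closes ring A as the dienone 14; an electrophilic acylation of the same furan carbon by 12 would form the same bond, so both conceivable pathways converge. Tautomerisation of 14 restores the furan and gives the benzofuran-7-ol 15, which is acetylated in the medium to 16. The closest known reaction type is the acetic anhydride and sodium acetate cyclisation of 4-aryl-but-3-enoic acids from the Stobbe condensation to aryl acetates, which is established for furyl substrates. No stereocentre is kept, since C7a of 14 is tetrahedral only transiently. Regioselectivity is secured because the furan has a single free alpha carbon and its other positions carry the chain, the ester and the aryl group. The required geometry (acid chain cis to the furan) should be supplied by equilibration of the alkene isomers through the extended enolate of 12 at the reaction temperature. The silyl ether cannot be acylated or eliminated, and the acetonide and the ethyl ester are inert to buffered acetic anhydride.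

Step 8
Reactants: 16 ethyl 7-acetoxy-2-(2,2-dimethyl-1,3-benzodioxol-5-yl)-4-[(triisopropylsilyloxy)methyl]-1-benzofuran-3-carboxylate
Product: 18 ethyl 2-(2,2-dimethyl-1,3-benzodioxol-5-yl)-7-(methoxymethoxy)-4-[(triisopropylsilyloxy)methyl]-1-benzofuran-3-carboxylate, via sodium aryloxide 17 (not isolated)
Conditions: NaOEt (1.05 equiv), THF, 0 °C; then MeOCH2Cl (1.3 equiv), 0 °C to rt
Reagents that add atoms: chloromethyl methyl ether, COCCl
Why: Ethoxide transesterifies the activated aryl acetate far faster than it could touch the hindered C3 ester (where exchange would in any case be degenerate), giving ethyl acetate and the sodium aryloxide 17, which is O-alkylated in the same flask (Williamson ether synthesis) without protonation to the phenol. The aryloxide exists only briefly at 0 °C, so the benzylic silyloxy group para to it should not be expelled as a quinone methide, and the phenol is masked before the hot hydroxide of step 9.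

Step 9
Reactants: 18 ethyl 2-(2,2-dimethyl-1,3-benzodioxol-5-yl)-7-(methoxymethoxy)-4-[(triisopropylsilyloxy)methyl]-1-benzofuran-3-carboxylate
Product: 19 2-(2,2-dimethyl-1,3-benzodioxol-5-yl)-7-(methoxymethoxy)-4-[(triisopropylsilyloxy)methyl]-1-benzofuran-3-carboxylic acid
Conditions: KOH, EtOH/H2O, 80 °C; then 1 M HCl to pH 4, 0 °C
Reagents that add atoms: potassium hydroxide, [K+].[OH-]
Why: Saponification of the hindered aryl ester, now the only base-labile group; the silyl ether, the methoxymethyl ether and the acetonide are stable to hydroxide and to the brief, cold acidification.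

Step 10
Reactants: 19 2-(2,2-dimethyl-1,3-benzodioxol-5-yl)-7-(methoxymethoxy)-4-[(triisopropylsilyloxy)methyl]-1-benzofuran-3-carboxylic acid
Product: 20 (2S,3R)-2-(2,2-dimethyl-1,3-benzodioxol-5-yl)-7-(methoxymethoxy)-4-[(triisopropylsilyloxy)methyl]-2,3-dihydro-1-benzofuran-3-carboxylic acid (cis)
Conditions: H2 (50 atm), [Ir(cod)(L*)][B(C6H3-3,5-(CF3)2)4] (2 mol%; L* = 7-[bis(3,5-di-tert-butylphenyl)phosphino]-7'-(4-benzyl-4,5-dihydrooxazol-2-yl)-1,1'-spirobiindane, one enantiomer), Et3N (0.5 equiv), MeOH, 50 °C
Reagents that add atoms: none
Why: Proposed new method: carboxylate-directed asymmetric hydrogenation of the benzofuran C2=C3 bond, in which the carboxylate binds the cationic iridium centre and the trivalent iridium dihydride delivers both hydrogens to one face, so that syn addition sets C2 and C3 cis and the chiral phosphine–oxazoline ligand selects the face that gives (2S,3R), while the product, an alpha-stereogenic carboxylate, cannot epimerise; the closest known reaction types are the iridium phosphine–oxazoline hydrogenation of tetrasubstituted alpha,beta-unsaturated carboxylic acids and the asymmetric hydrogenation of benzofuran C2=C3 bonds with ruthenium carbene and iridium N,P catalysts.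

Step 11
Reactants: 21 (−)-shikimic acid
Product: 22 tert-butyl (3R,4S,5R)-3,4,5-trihydroxycyclohex-1-ene-1-carboxylate
Conditions: O-tert-butyl-N,N'-diisopropylisourea, THF/DMF, rt to 40 °C
Reagents that add atoms: O-tert-butyl-N,N'-diisopropylisourea, CC(C)NC(=NC(C)C)OC(C)(C)C
Why: tert-Butylation of the carboxylic acid by the isourea (protonation by the acid, then tert-butyl transfer to the carboxylate); the hydroxyl groups are not acidic enough to react without a copper catalyst.

Step 12
Reactants: 22 tert-butyl (3R,4S,5R)-3,4,5-trihydroxycyclohex-1-ene-1-carboxylate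
Product: 23 tert-butyl 3,4-O-isopropylidene shikimate [tert-butyl (3aR,7R,7aS)-7-hydroxy-2,2-dimethyl-3a,6,7,7a-tetrahydro-1,3-benzodioxole-5-carboxylate]
Conditions: 2,2-dimethoxypropane, camphorsulfonic acid (cat.), acetone, rt
Reagents that add atoms: 2,2-dimethoxypropane, COC(C)(C)OC
Why: Acetonide formation selects the cis 3,4-diol (cis-fused dioxolane) over the trans 4,5-diol and leaves the 5-hydroxyl free; no stereocentre is touched.

Step 13
Reactants: 20 (2S,3R)-2-(2,2-dimethyl-1,3-benzodioxol-5-yl)-7-(methoxymethoxy)-4-[(triisopropylsilyloxy)methyl]-2,3-dihydro-1-benzofuran-3-carboxylic acid; 23 tert-butyl 3,4-O-isopropylidene shikimate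
Product: 24 tert-butyl 3,4-O-isopropylidene-5-O-[(2S,3R)-2-(2,2-dimethyl-1,3-benzodioxol-5-yl)-7-(methoxymethoxy)-4-[(triisopropylsilyloxy)methyl]-2,3-dihydro-1-benzofuran-3-carbonyl]shikimate
Conditions: iPrN=C=NiPr, DMAP (0.1 equiv), CH2Cl2, −20 to 0 °C
Reagents that add atoms: none
Why: Steglich esterification; the hydroxyl oxygen of 23 is the nucleophile, so C5 keeps its configuration, and low temperature with a catalytic amount of DMAP should limit ketene formation and epimerisation at C3.

Step 14
Reactants: 24 tert-butyl 3,4-O-isopropylidene-5-O-[(2S,3R)-2-(2,2-dimethyl-1,3-benzodioxol-5-yl)-7-(methoxymethoxy)-4-[(triisopropylsilyloxy)methyl]-2,3-dihydro-1-benzofuran-3-carbonyl]shikimate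
Product: 26 tert-butyl 3,4-O-isopropylidene-5-O-[(2S,3R)-2-(2,2-dimethyl-1,3-benzodioxol-5-yl)-4-formyl-7-(methoxymethoxy)-2,3-dihydro-1-benzofuran-3-carbonyl]shikimate, via benzylic alcohol 25 (not isolated)
Conditions: HF·pyridine, pyridine, THF, 0 °C to rt; then MnO2, CH2Cl2, rt (crude alcohol, no chromatography)
Reagents that add atoms: none
Why: Buffered fluoride cleaves the primary silyl ether without enolising C3, and MnO2, selective for benzylic alcohols, oxidises 25 at once so that it has little time to lactonise onto the C3 ester.

Step 15
Reactants: 26 tert-butyl 3,4-O-isopropylidene-5-O-[(2S,3R)-2-(2,2-dimethyl-1,3-benzodioxol-5-yl)-4-formyl-7-(methoxymethoxy)-2,3-dihydro-1-benzofuran-3-carbonyl]shikimate; 27 tert-butyl (triphenylphosphoranylidene)acetate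
Product: 28 tert-butyl 3,4-O-isopropylidene-5-O-[(2S,3R)-4-[(E)-3-tert-butoxy-3-oxoprop-1-en-1-yl]-2-(2,2-dimethyl-1,3-benzodioxol-5-yl)-7-(methoxymethoxy)-2,3-dihydro-1-benzofuran-3-carbonyl]shikimate
Conditions: 27 (1.5 equiv), toluene, rt to 40 °C
Reagents that add atoms: none
Why: Wittig olefination with a stabilised ylide should give the (E)-cinnamate under neutral conditions; the ylide is too weak a base to epimerise C3.

Step 16
Reactants: 28 tert-butyl 3,4-O-isopropylidene-5-O-[(2S,3R)-4-[(E)-3-tert-butoxy-3-oxoprop-1-en-1-yl]-2-(2,2-dimethyl-1,3-benzodioxol-5-yl)-7-(methoxymethoxy)-2,3-dihydro-1-benzofuran-3-carbonyl]shikimate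
Product: 29 5-O-[(2S,3R)-4-[(E)-2-carboxyethenyl]-2-(3,4-dihydroxyphenyl)-7-hydroxy-2,3-dihydro-1-benzofuran-3-carbonyl]shikimic acid (CNP0312618.1)
Conditions: CF3CO2H/H2O (9:1), 0 °C to rt
Reagents that add atoms: none
Why: Acidolysis removes in one operation both tert-butyl esters, both isopropylidene acetals and the methoxymethyl ether; water traps the cations, the ester link is stable to acid, and low temperature with short exposure should limit ionisation of the C2–O1 bond, which the C3 carbonyl disfavours.

## Compound list

1 | 4-bromocatechol | Oc1ccc(Br)cc1O | starting material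
2 | 5-bromo-2,2-dimethyl-1,3-benzodioxole | CC1(C)Oc2ccc(Br)cc2O1 | intermediate
3 | diethyl furan-3,4-dicarboxylate | CCOC(=O)c1cocc1C(=O)OCC | starting material
4 | diethyl 2-(2,2-dimethyl-1,3-benzodioxol-5-yl)furan-3,4-dicarboxylate | CCOC(=O)c1coc(-c2ccc3OC(C)(C)Oc3c2)c1C(=O)OCC | intermediate
5 | 5-(2,2-dimethyl-1,3-benzodioxol-5-yl)-4-(ethoxycarbonyl)furan-3-carboxylic acid | OC(=O)c1coc(-c2ccc3OC(C)(C)Oc3c2)c1C(=O)OCC | intermediate
6 | ethyl 4-(chlorocarbonyl)-2-(2,2-dimethyl-1,3-benzodioxol-5-yl)furan-3-carboxylate | ClC(=O)c1coc(-c2ccc3OC(C)(C)Oc3c2)c1C(=O)OCC | intermediate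
7 | trimethylsilyl 3-[5-(2,2-dimethyl-1,3-benzodioxol-5-yl)-4-(ethoxycarbonyl)furan-3-yl]-3-oxo-2-(trimethylsilyloxy)propanoate (racemic) | C[Si](C)(C)OC(=O)C(O[Si](C)(C)C)C(=O)c1coc(-c2ccc3OC(C)(C)Oc3c2)c1C(=O)OCC | intermediate
8 | ethyl 2-(2,2-dimethyl-1,3-benzodioxol-5-yl)-4-(hydroxyacetyl)furan-3-carboxylate | OCC(=O)c1coc(-c2ccc3OC(C)(C)Oc3c2)c1C(=O)OCC | intermediate
9 | ethyl 2-(2,2-dimethyl-1,3-benzodioxol-5-yl)-4-[(triisopropylsilyloxy)acetyl]furan-3-carboxylate | CC(C)[Si](OCC(=O)c1coc(-c2ccc3OC(C)(C)Oc3c2)c1C(=O)OCC)(C(C)C)C(C)C | intermediate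
10 | (2-carboxyethyl)triphenylphosphonium bromide | OC(=O)CC[P+](c1ccccc1)(c1ccccc1)c1ccccc1.[Br-] | starting material
11 | (3E)-4-[5-(2,2-dimethyl-1,3-benzodioxol-5-yl)-4-(ethoxycarbonyl)furan-3-yl]-5-(triisopropylsilyloxy)pent-3-enoic acid (a 4-(furan-3-yl)but-3-enoic acid with silyloxymethyl on C4; acid chain cis to the furan) | OC(=O)C/C=C(/CO[Si](C(C)C)(C(C)C)C(C)C)c1coc(-c2ccc3OC(C)(C)Oc3c2)c1C(=O)OCC | intermediate
12 | mixed anhydride of 11 with acetic acid | CC(=O)OC(=O)C/C=C(/CO[Si](C(C)C)(C(C)C)C(C)C)c1coc(-c2ccc3OC(C)(C)Oc3c2)c1C(=O)OCC | intermediate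
13 | ethyl 2-(2,2-dimethyl-1,3-benzodioxol-5-yl)-4-[(2E)-5-oxo-1-(triisopropylsilyloxy)penta-2,4-dien-2-yl]furan-3-carboxylate (dienylketene) | O=C=C/C=C(/CO[Si](C(C)C)(C(C)C)C(C)C)c1coc(-c2ccc3OC(C)(C)Oc3c2)c1C(=O)OCC | intermediate
14 | ethyl 2-(2,2-dimethyl-1,3-benzodioxol-5-yl)-7-oxo-4-[(triisopropylsilyloxy)methyl]-7,7a-dihydro-1-benzofuran-3-carboxylate (racemic at C7a) | O=C1C=CC(CO[Si](C(C)C)(C(C)C)C(C)C)=C2C(C(=O)OCC)=C(c3ccc4OC(C)(C)Oc4c3)OC12 | intermediate
15 | ethyl 2-(2,2-dimethyl-1,3-benzodioxol-5-yl)-7-hydroxy-4-[(triisopropylsilyloxy)methyl]-1-benzofuran-3-carboxylate | CCOC(=O)c1c(-c2ccc3OC(C)(C)Oc3c2)oc2c(O)ccc(CO[Si](C(C)C)(C(C)C)C(C)C)c12 | intermediate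
16 | ethyl 7-acetoxy-2-(2,2-dimethyl-1,3-benzodioxol-5-yl)-4-[(triisopropylsilyloxy)methyl]-1-benzofuran-3-carboxylate | CCOC(=O)c1c(-c2ccc3OC(C)(C)Oc3c2)oc2c(OC(C)=O)ccc(CO[Si](C(C)C)(C(C)C)C(C)C)c12 | intermediate
17 | sodium 2-(2,2-dimethyl-1,3-benzodioxol-5-yl)-3-(ethoxycarbonyl)-4-[(triisopropylsilyloxy)methyl]-1-benzofuran-7-olate | CCOC(=O)c1c(-c2ccc3OC(C)(C)Oc3c2)oc2c([O-])ccc(CO[Si](C(C)C)(C(C)C)C(C)C)c12.[Na+] | intermediate
18 | ethyl 2-(2,2-dimethyl-1,3-benzodioxol-5-yl)-7-(methoxymethoxy)-4-[(triisopropylsilyloxy)methyl]-1-benzofuran-3-carboxylate | CCOC(=O)c1c(-c2ccc3OC(C)(C)Oc3c2)oc2c(OCOC)ccc(CO[Si](C(C)C)(C(C)C)C(C)C)c12 | intermediate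
19 | 2-(2,2-dimethyl-1,3-benzodioxol-5-yl)-7-(methoxymethoxy)-4-[(triisopropylsilyloxy)methyl]-1-benzofuran-3-carboxylic acid | OC(=O)c1c(-c2ccc3OC(C)(C)Oc3c2)oc2c(OCOC)ccc(CO[Si](C(C)C)(C(C)C)C(C)C)c12 | intermediate
20 | (2S,3R)-2-(2,2-dimethyl-1,3-benzodioxol-5-yl)-7-(methoxymethoxy)-4-[(triisopropylsilyloxy)methyl]-2,3-dihydro-1-benzofuran-3-carboxylic acid (cis) | CC(C)[Si](OCc1ccc(OCOC)c2c1[C@@H](C(O)=O)[C@@H](c1ccc3OC(C)(C)Oc3c1)O2)(C(C)C)C(C)C | intermediate
21 | (−)-shikimic acid, (3R,4S,5R)-3,4,5-trihydroxycyclohex-1-ene-1-carboxylic acid | O[C@@H]1CC(C(=O)O)=C[C@@H](O)[C@H]1O | starting material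
22 | tert-butyl (3R,4S,5R)-3,4,5-trihydroxycyclohex-1-ene-1-carboxylate (tert-butyl shikimate) | O[C@@H]1CC(C(=O)OC(C)(C)C)=C[C@@H](O)[C@H]1O | intermediate
23 | tert-butyl 3,4-O-isopropylidene shikimate, tert-butyl (3aR,7R,7aS)-7-hydroxy-2,2-dimethyl-3a,6,7,7a-tetrahydro-1,3-benzodioxole-5-carboxylate | O[C@@H]1CC(C(=O)OC(C)(C)C)=C[C@H]2OC(C)(C)O[C@H]21 | intermediate
24 | ester of acid 20 with the 5-hydroxyl of 23 (cis 2S,3R; shikimate configuration unchanged) | CC(C)[Si](OCc1ccc(OCOC)c2c1[C@@H](C(=O)O[C@@H]1CC(C(=O)OC(C)(C)C)=C[C@H]3OC(C)(C)O[C@H]31)[C@@H](c1ccc3OC(C)(C)Oc3c1)O2)(C(C)C)C(C)C | intermediate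
25 | 4-(hydroxymethyl) analogue of 24 (silyl group removed) | OCc1ccc(OCOC)c2c1[C@@H](C(=O)O[C@@H]1CC(C(=O)OC(C)(C)C)=C[C@H]3OC(C)(C)O[C@H]31)[C@@H](c1ccc3OC(C)(C)Oc3c1)O2 | intermediate
26 | 4-formyl compound: tert-butyl 3,4-O-isopropylidene-5-O-[(2S,3R)-2-(2,2-dimethyl-1,3-benzodioxol-5-yl)-4-formyl-7-(methoxymethoxy)-2,3-dihydro-1-benzofuran-3-carbonyl]shikimate | O=Cc1ccc(OCOC)c2c1[C@@H](C(=O)O[C@@H]1CC(C(=O)OC(C)(C)C)=C[C@H]3OC(C)(C)O[C@H]31)[C@@H](c1ccc3OC(C)(C)Oc3c1)O2 | intermediate
27 | tert-butyl (triphenylphosphoranylidene)acetate | CC(C)(C)OC(=O)C=P(c1ccccc1)(c1ccccc1)c1ccccc1 | starting material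
28 | fully protected target: (E)-tert-butyl acrylate at C4, methoxymethyl ether at C7, catechol acetonide, shikimate tert-butyl ester 3,4-acetonide; cis (2S,3R) | CC(C)(C)OC(=O)/C=C/c1ccc(OCOC)c2c1[C@@H](C(=O)O[C@@H]1CC(C(=O)OC(C)(C)C)=C[C@H]3OC(C)(C)O[C@H]31)[C@@H](c1ccc3OC(C)(C)Oc3c1)O2 | intermediate
29 | CNP0312618.1, 5-O-[(2S,3R)-4-[(E)-2-carboxyethenyl]-2-(3,4-dihydroxyphenyl)-7-hydroxy-2,3-dihydro-1-benzofuran-3-carbonyl]shikimic acid | O=C(O)/C=C/c1ccc(O)c2c1[C@@H](C(=O)O[C@@H]1CC(C(=O)O)=C[C@@H](O)[C@H]1O)[C@@H](c1ccc(O)c(O)c1)O2 | target

## Step count and least certain steps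

Total: 16 steps. Longest linear sequence: 14 steps (steps 1 to 10 and 13 to 16); steps 11 and 12 make the second fragment.

**Step 10 (asymmetric hydrogenation).** Slow hydrogen uptake and poor facial selectivity are the likely failures: the C2=C3 bond is tetrasubstituted, part of an aromatic furan, electron-rich at C2 and crowded by the peri silyloxymethyl group, and no catalyst has a record on this substrate class. The fallback uses known chemistry and sets out from 19. Heterogeneous syn hydrogenation (H2, 10 to 20 atm, 10% Pd/C, EtOAc), the established way from benzofurans to cis-2,3-dihydrobenzofurans, should give the racemic cis acid, that is 20 together with its enantiomer, (2R,3S)-2-(2,2-dimethyl-1,3-benzodioxol-5-yl)-7-(methoxymethoxy)-4-[(triisopropylsilyloxy)methyl]-2,3-dihydro-1-benzofuran-3-carboxylic acid F1. Esterification of the racemate with enantiopure 23 as in step 13 would give 24 and its (2R,3S) diastereomer F2, to be separated by chromatography. The fallback returns to the route at 24, at the cost of half the material.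

**Step 7 (key step).** Incomplete equilibration of the alkene isomers, slow closure onto the ester-deactivated furan, and thermal degradation (ketene oligomerisation, loss of the silyl group) at 125 °C are the likely failures. The fallback changes the ring closure from a thermal ketene electrocyclisation to a low-temperature electrophilic acylation and sets out from 11. After equilibration of the alkene isomers with a trace of iodine in light, trifluoroacetic anhydride in CH2Cl2 at 0 °C should form the mixed trifluoroacetic anhydride and acylate the furan alpha carbon, a known variant for such acids. This would give ethyl 2-(2,2-dimethyl-1,3-benzodioxol-5-yl)-7-(trifluoroacetoxy)-4-[(triisopropylsilyloxy)methyl]-1-benzofuran-3-carboxylate F3. Treatment of F3 with NaOEt in THF at 0 °C, as for 16 in step 8, should cleave the still more labile trifluoroacetate and return to the route at 17, which is methoxymethylated in the same flask.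

**Step 6 (Wittig olefination of the ketone).** Enolisation of the alpha-silyloxy ketone by the basic ylide, fragmentation of the carboxylate ylide to acrylate and triphenylphosphine, and low conversion at a hindered ketone are the likely failures. The fallback sets out from 9. The oxido ylide from (3-hydroxypropyl)triphenylphosphonium bromide and two equivalents of base, which behaves well with ketones, would give the homoallylic alcohol ethyl 2-(2,2-dimethyl-1,3-benzodioxol-5-yl)-4-[(2E)-5-hydroxy-1-(triisopropylsilyloxy)pent-2-en-2-yl]furan-3-carboxylate F4. Oxidation with TEMPO (cat.) and PhI(OAc)2 in MeCN/H2O would give the acid and return to the route at 11.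

**Step 13 (esterification).** Epimerisation at C3 through a ketene or enol of the activated acid is the main risk, made worse by slow acylation of a hindered secondary alcohol and by N-acylurea formation. The fallback makes the acid the nucleophile, so that it is never activated, and sets out from 23. Mitsunobu inversion with 4-nitrobenzoic acid (PPh3, diisopropyl azodicarboxylate) would give tert-butyl 3,4-O-isopropylidene-5-O-(4-nitrobenzoyl)-5-epi-shikimate F5. Methanolysis (K2CO3, MeOH) would give tert-butyl 3,4-O-isopropylidene-5-epi-shikimate F6. A second Mitsunobu reaction of F6 with acid 20 inverts C5 back and returns to the route at 24.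

**Step 14 (desilylation and oxidation).** Lactonisation of the liberated hydroxymethyl group of 25 onto the C3 ester, with loss of 23, is the risk; the peri geometry favours it and traces of acid or fluoride base catalyse it. The fallback changes the order of events so that the alcohol only ever faces a carboxylate, and sets out from 20. Bu4NF in THF would give the hydroxy acid (2S,3R)-2-(2,2-dimethyl-1,3-benzodioxol-5-yl)-4-(hydroxymethyl)-7-(methoxymethoxy)-2,3-dihydro-1-benzofuran-3-carboxylic acid F7, kept as its tetrabutylammonium salt and not acidified. MnO2 would oxidise it to the aldehyde acid (2S,3R)-2-(2,2-dimethyl-1,3-benzodioxol-5-yl)-4-formyl-7-(methoxymethoxy)-2,3-dihydro-1-benzofuran-3-carboxylic acid F8. Ylide 27 would convert F8 into the acrylate acid (2S,3R)-4-[(E)-3-tert-butoxy-3-oxoprop-1-en-1-yl]-2-(2,2-dimethyl-1,3-benzodioxol-5-yl)-7-(methoxymethoxy)-2,3-dihydro-1-benzofuran-3-carboxylic acid F9. Esterification of F9 with 23 as in step 13 returns to the route at 28.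

## Further compounds

F1 | step 10 | (2R,3S)-2-(2,2-dimethyl-1,3-benzodioxol-5-yl)-7-(methoxymethoxy)-4-[(triisopropylsilyloxy)methyl]-2,3-dihydro-1-benzofuran-3-carboxylic acid (enantiomer of 20) | CC(C)[Si](OCc1ccc(OCOC)c2c1[C@H](C(O)=O)[C@H](c1ccc3OC(C)(C)Oc3c1)O2)(C(C)C)C(C)C
F2 | step 10 | (2R,3S) diastereomer of 24 (ester of F1 with 23) | CC(C)[Si](OCc1ccc(OCOC)c2c1[C@H](C(=O)O[C@@H]1CC(C(=O)OC(C)(C)C)=C[C@H]3OC(C)(C)O[C@H]31)[C@H](c1ccc3OC(C)(C)Oc3c1)O2)(C(C)C)C(C)C
F3 | step 7 | ethyl 2-(2,2-dimethyl-1,3-benzodioxol-5-yl)-7-(trifluoroacetoxy)-4-[(triisopropylsilyloxy)methyl]-1-benzofuran-3-carboxylate | CCOC(=O)c1c(-c2ccc3OC(C)(C)Oc3c2)oc2c(OC(=O)C(F)(F)F)ccc(CO[Si](C(C)C)(C(C)C)C(C)C)c12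
F4 | step 6 | ethyl 2-(2,2-dimethyl-1,3-benzodioxol-5-yl)-4-[(2E)-5-hydroxy-1-(triisopropylsilyloxy)pent-2-en-2-yl]furan-3-carboxylate | OCC/C=C(/CO[Si](C(C)C)(C(C)C)C(C)C)c1coc(-c2ccc3OC(C)(C)Oc3c2)c1C(=O)OCC
F5 | step 13 | tert-butyl 3,4-O-isopropylidene-5-O-(4-nitrobenzoyl)-5-epi-shikimate | O=C(O[C@H]1CC(C(=O)OC(C)(C)C)=C[C@H]2OC(C)(C)O[C@H]21)c1ccc(cc1)[N+](=O)[O-]
F6 | step 13 | tert-butyl 3,4-O-isopropylidene-5-epi-shikimate | O[C@H]1CC(C(=O)OC(C)(C)C)=C[C@H]2OC(C)(C)O[C@H]21
F7 | step 14 | (2S,3R)-2-(2,2-dimethyl-1,3-benzodioxol-5-yl)-4-(hydroxymethyl)-7-(methoxymethoxy)-2,3-dihydro-1-benzofuran-3-carboxylic acid | OCc1ccc(OCOC)c2c1[C@@H](C(O)=O)[C@@H](c1ccc3OC(C)(C)Oc3c1)O2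
F8 | step 14 | (2S,3R)-2-(2,2-dimethyl-1,3-benzodioxol-5-yl)-4-formyl-7-(methoxymethoxy)-2,3-dihydro-1-benzofuran-3-carboxylic acid | O=Cc1ccc(OCOC)c2c1[C@@H](C(O)=O)[C@@H](c1ccc3OC(C)(C)Oc3c1)O2
F9 | step 14 | (2S,3R)-4-[(E)-3-tert-butoxy-3-oxoprop-1-en-1-yl]-2-(2,2-dimethyl-1,3-benzodioxol-5-yl)-7-(methoxymethoxy)-2,3-dihydro-1-benzofuran-3-carboxylic acid | CC(C)(C)OC(=O)/C=C/c1ccc(OCOC)c2c1[C@@H](C(O)=O)[C@@H](c1ccc3OC(C)(C)Oc3c1)O2
A1 | alternative 1 | shikimate (tert-butyl ester, 3,4-acetonide) 2-diazo-2-arylacetate with ortho (2,2-dimethyl-1,3-benzodioxol-5-yl)methoxy, tert-butyldimethylsilyloxy and (E)-tert-butyl acrylate groups on the aryl ring | CC(C)(C)OC(=O)/C=C/c1ccc(O[Si](C)(C)C(C)(C)C)c(OCc2ccc3OC(C)(C)Oc3c2)c1C(=[N+]=[N-])C(=O)O[C@@H]1CC(C(=O)OC(C)(C)C)=C[C@H]2OC(C)(C)O[C@H]21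
A2 | alternative 1 | protected target with tert-butyldimethylsilyl ether at C7, cis (2S,3R) | CC(C)(C)OC(=O)/C=C/c1ccc(O[Si](C)(C)C(C)(C)C)c2c1[C@@H](C(=O)O[C@@H]1CC(C(=O)OC(C)(C)C)=C[C@H]3OC(C)(C)O[C@H]31)[C@@H](c1ccc3OC(C)(C)Oc3c1)O2
A3 | alternative 2 | ethynyl ether of the 1-aryl-2-(furan-2-yl)-3-(triisopropylsilyloxy)propan-1-ol whose furan carries a 3-(tert-butyldimethylsilyloxymethyl) group | C#CO[C@H](c1ccc2OC(C)(C)Oc2c1)[C@H](CO[Si](C(C)C)(C(C)C)C(C)C)c1occc1CO[Si](C)(C)C(C)(C)C
A4 | alternative 2 | cis 7-hydroxy-2-aryl-2,3-dihydrobenzofuran with triisopropylsilyloxymethyl at C3 and tert-butyldimethylsilyloxymethyl at C4 | CC(C)(C)[Si](C)(C)OCc1ccc(O)c2c1[C@@H](CO[Si](C(C)C)(C(C)C)C(C)C)[C@@H](c1ccc3OC(C)(C)Oc3c1)O2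
A5 | alternative 3 | 2-[(E)-2-(2,2-dimethyl-1,3-benzodioxol-5-yl)ethenyl]-3-hydroxy-4-(methoxymethoxy)benzaldehyde | O=Cc1ccc(OCOC)c(O)c1/C=C/c1ccc2OC(C)(C)Oc2c1
A6 | alternative 3 | cis (2S,3R) dihydrobenzofuran shikimate ester with the C4 aldehyde (same compound as 26) | O=Cc1ccc(OCOC)c2c1[C@@H](C(=O)O[C@@H]1CC(C(=O)OC(C)(C)C)=C[C@H]3OC(C)(C)O[C@H]31)[C@@H](c1ccc3OC(C)(C)Oc3c1)O2
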